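**Plan**

- Retrosynthesis: the angelate O–CH2 bond and the central C2=C3 double bond are cut in one operation, giving potassium (Z)-2-methylbut-2-enoate, acetaldehyde and a cinnamyl 2-phosphonoacrylate. The acrylate C=CH2 is then traced back through a selenoxide to a 2-phosphonopropanoate, the C–CH3 bond to a phosphonoacetate, and the ester C–O bond to bis(trifluoroethyl)phosphonoacetic acid and (E)-3,4-dimethoxycinnamyl alcohol.
- Enabling feature: the target has no ring. C2 of its central but-2-enoate carries both the CH2 carbon bound to the angelate oxygen and the C2=C3 double bond (C4 methyl cis to the C1 ester carbonyl). C2 can therefore be the alpha-carbon of a phosphonoacrylate, its CH2 the Michael terminus, and C3–C4 come from acetaldehyde.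
- Forward: the chain is joined linearly (cinnamyl ester, alpha-methyl, alpha-selenide, acrylate) and completed by the three-component union; no ring arises at any stage.
- Stereochemistry: the target has no stereocentre. The E-cinnamyl and Z-angelate double bonds are bought and never activated. The central Z double bond is set in the last step by kinetic control of the bis(trifluoroethyl) phosphonate.

Key step: step 7

Remark on the chemistry: the saturated 2-phosphonopropanoate intermediates and the aldol-type adduct of the last step are chiral but racemic (one enantiomer of the adduct is drawn), and their stereocentres are destroyed before the target is reached.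

**Route**

Step 1
Reactants: 1 methyl 2-[bis(2,2,2-trifluoroethoxy)phosphoryl]acetate
Product: 2 2-[bis(2,2,2-trifluoroethoxy)phosphoryl]acetic acid
Conditions: LiOH·H2O (1.1 equiv), THF/H2O, 0 °C; then 1 M HCl to pH 2, EtOAc extraction
Reagents that add atoms: lithium hydroxide, [Li+].[OH-]
Why: Ester saponification: at 0 °C with only a slight excess of LiOH, hydroxide should attack the carboxyl carbon, which the alpha-phosphoryl group activates, much faster than phosphorus, so both trifluoroethyl P–O bonds should survive and acidification frees the acid.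

Step 2
Reactants: 2 2-[bis(2,2,2-trifluoroethoxy)phosphoryl]acetic acid; 3 (E)-3-(3,4-dimethoxyphenyl)prop-2-en-1-ol
Product: 4 (E)-3-(3,4-dimethoxyphenyl)allyl 2-[bis(2,2,2-trifluoroethoxy)phosphoryl]acetate
Conditions: N-ethyl-N'-(3-dimethylaminopropyl)carbodiimide hydrochloride (EDC·HCl), 4-(dimethylamino)pyridine (DMAP, 0.1 equiv), CH2Cl2, 0 °C → rt
Reagents that add atoms: none
Why: Steglich esterification: the carbodiimide activates the acid and DMAP transfers the acyl group to the primary allylic alcohol under near-neutral conditions, which the electron-rich, acid-sensitive cinnamyl system and the P–O bonds should tolerate.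

Step 3
Reactants: 4 (E)-3-(3,4-dimethoxyphenyl)allyl 2-[bis(2,2,2-trifluoroethoxy)phosphoryl]acetate
Product: 5 (E)-3-(3,4-dimethoxyphenyl)allyl 2-[bis(2,2,2-trifluoroethoxy)phosphoryl]propanoate (racemic)
Conditions: NaH (0.95 equiv), THF, 0 °C; MeI (1.5 equiv), 0 °C → rt
Reagents that add atoms: iodomethane, CI
Why: C-Alkylation of a phosphonoacetate carbanion: NaH deprotonates the doubly activated CH2 irreversibly and the soft carbanion is methylated by SN2 on iodomethane, a slight deficit of base and the lower acidity of the product limiting dimethylation; the new stereocentre is racemic and is removed in step 5.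

Step 4
Reactants: 5 (E)-3-(3,4-dimethoxyphenyl)allyl 2-[bis(2,2,2-trifluoroethoxy)phosphoryl]propanoate
Product: 6 (E)-3-(3,4-dimethoxyphenyl)allyl 2-[bis(2,2,2-trifluoroethoxy)phosphoryl]-2-(phenylselanyl)propanoate (racemic)
Conditions: NaH (1.05 equiv), THF, 0 °C; PhSeBr (1.05 equiv), −78 °C → 0 °C
Reagents that add atoms: benzeneselenenyl bromide, Br[Se]c1ccccc1
Why: Electrophilic selenenylation of a stabilised carbanion: the tertiary sodium carbanion attacks selenium of PhSeBr at −78 °C far faster than the reagent can add to the cinnamyl double bond, giving the quaternary selenide as a racemate whose stereocentre disappears in step 5.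

Step 5
Reactants: 6 (E)-3-(3,4-dimethoxyphenyl)allyl 2-[bis(2,2,2-trifluoroethoxy)phosphoryl]-2-(phenylselanyl)propanoate
Product: 8 (E)-3-(3,4-dimethoxyphenyl)allyl 2-[bis(2,2,2-trifluoroethoxy)phosphoryl]acrylate, via selenoxide 7 (not isolated)
Conditions: 30% aq. H2O2 (2.2 equiv), CH2Cl2, 0 °C → 20 °C; brief cold aq. NaHCO3 wash; concentrated cold and used at once as a THF solution
Reagents that add atoms: none
Why: Selenoxide elimination: H2O2 oxidises selenium to the selenoxide 7, which undergoes syn-elimination at or below room temperature and, having beta-hydrogens only on the methyl group, can deliver only the 1,1-disubstituted alkene, under non-basic conditions that should spare the P–O bonds and not trigger anionic polymerisation of the product.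

Step 6
Reactants: 9 angelic acid [(Z)-2-methylbut-2-enoic acid]
Product: 10 potassium (Z)-2-methylbut-2-enoate (potassium angelate)
Conditions: KOt-Bu (0.98 equiv, added to the acid), THF, 0 °C; evaporation; high vacuum
Reagents that add atoms: potassium tert-butoxide, CC(C)(C)[O-].[K+]
Why: Acid–base neutralisation: adding slightly less than one equivalent of KOt-Bu to the acid leaves no free alkoxide, so the Z double bond should not isomerise, and evaporation of THF and tert-butanol leaves the anhydrous salt.

Step 7
Reactants: 10 potassium (Z)-2-methylbut-2-enoate; 8 (E)-3-(3,4-dimethoxyphenyl)allyl 2-[bis(2,2,2-trifluoroethoxy)phosphoryl]acrylate; 11 acetaldehyde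
Product: 14 Morinin L [(E)-3-(3,4-dimethoxyphenyl)allyl (Z)-2-{[(Z)-2-methylbut-2-enoyl]oxymethyl}but-2-enoate], via potassium phosphonate carbanion 12 (not isolated), via potassium beta-alkoxide adduct 13 (not isolated)
Conditions: 10 (3 equiv), 18-crown-6 (3 equiv), 11 (5 equiv), THF, −78 °C; 8 in THF added over 2 h by syringe pump; −78 → −40 °C; NaH2PO4/Na2HPO4 buffer (pH 7) at −40 °C; chromatography on silica gel pre-washed with the same buffer
Reagents that add atoms: none
Why: Proposed new method: the crown-separated carboxylate oxygen of 10 adds reversibly to the unsubstituted CH2 terminus of the doubly activated alkene of 8 (oxa-Michael addition) to give the phosphonate carbanion 12, which is the anion of a Still-Gennari olefination and is pulled out of the addition/beta-elimination equilibrium by capture with acetaldehyde (adduct 13) and syn-elimination of potassium bis(2,2,2-trifluoroethyl) phosphate. The closest known reaction types are the tandem Michael/Horner-Wadsworth-Emmons reactions of 2-phosphonoacrylates with alkoxide, amine and carbon nucleophiles and the Still-Gennari olefination of alpha-substituted bis(trifluoroethyl) phosphonoacetates; the carboxylate donor is the element without precedent. No ring is closed and no stereocentre is created in the product, the only stereochemical element set being the C2=C3 double bond. Its Z geometry (C4 methyl cis to the ester carbonyl) should follow from kinetic control, because the electron-poor trifluoroethoxy groups speed up P–O closure and fragmentation so that the initial aldol-type addition is not reversed, and the potassium/18-crown-6 counter-ion at −78 °C gives no chelated, equilibrating adduct. The chemoselectivity needed is the three-component union instead of anionic oligomerisation of 8, and it is secured by feeding 8 slowly into an excess of 10 and 11 so that each carbanion meets aldehyde before it meets another acrylate. The angelate double bond should keep its Z geometry because angelic acid is used only as its carboxylate nucleophile and its acyl carbon is at no point converted into a chloride, anhydride or other activated form.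

**Compound list**

1 | methyl 2-[bis(2,2,2-trifluoroethoxy)phosphoryl]acetate | COC(=O)CP(=O)(OCC(F)(F)F)OCC(F)(F)F | starting material
2 | 2-[bis(2,2,2-trifluoroethoxy)phosphoryl]acetic acid | OC(=O)CP(=O)(OCC(F)(F)F)OCC(F)(F)F | intermediate
3 | (E)-3-(3,4-dimethoxyphenyl)prop-2-en-1-ol | OC/C=C/c1ccc(OC)c(OC)c1 | starting material
4 | (E)-3-(3,4-dimethoxyphenyl)allyl 2-[bis(2,2,2-trifluoroethoxy)phosphoryl]acetate | O=C(CP(=O)(OCC(F)(F)F)OCC(F)(F)F)OC/C=C/c1ccc(OC)c(OC)c1 | intermediate
5 | (E)-3-(3,4-dimethoxyphenyl)allyl 2-[bis(2,2,2-trifluoroethoxy)phosphoryl]propanoate, racemic | CC(C(=O)OC/C=C/c1ccc(OC)c(OC)c1)P(=O)(OCC(F)(F)F)OCC(F)(F)F | intermediate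
6 | (E)-3-(3,4-dimethoxyphenyl)allyl 2-[bis(2,2,2-trifluoroethoxy)phosphoryl]-2-(phenylselanyl)propanoate, racemic | CC([Se]c1ccccc1)(C(=O)OC/C=C/c1ccc(OC)c(OC)c1)P(=O)(OCC(F)(F)F)OCC(F)(F)F | intermediate
7 | (E)-3-(3,4-dimethoxyphenyl)allyl 2-[bis(2,2,2-trifluoroethoxy)phosphoryl]-2-(phenylseleninyl)propanoate, mixture of diastereomers, formed in the flask | CC([Se](=O)c1ccccc1)(C(=O)OC/C=C/c1ccc(OC)c(OC)c1)P(=O)(OCC(F)(F)F)OCC(F)(F)F | intermediate
8 | (E)-3-(3,4-dimethoxyphenyl)allyl 2-[bis(2,2,2-trifluoroethoxy)phosphoryl]acrylate | C=C(C(=O)OC/C=C/c1ccc(OC)c(OC)c1)P(=O)(OCC(F)(F)F)OCC(F)(F)F | intermediate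
9 | angelic acid, (Z)-2-methylbut-2-enoic acid | C/C=C(/C)C(=O)O | starting material
10 | potassium (Z)-2-methylbut-2-enoate | C/C=C(/C)C(=O)[O-].[K+] | intermediate
11 | acetaldehyde | CC=O | starting material
12 | potassium carbanion of (E)-3-(3,4-dimethoxyphenyl)allyl 3-{[(Z)-2-methylbut-2-enoyl]oxy}-2-[bis(2,2,2-trifluoroethoxy)phosphoryl]propanoate, formed in the flask | C/C=C(/C)C(=O)OC[C-](C(=O)OC/C=C/c1ccc(OC)c(OC)c1)P(=O)(OCC(F)(F)F)OCC(F)(F)F.[K+] | intermediate
13 | potassium (2S*,3S*)-alkoxide of (E)-3-(3,4-dimethoxyphenyl)allyl 3-hydroxy-2-{[(Z)-2-methylbut-2-enoyl]oxymethyl}-2-[bis(2,2,2-trifluoroethoxy)phosphoryl]butanoate, racemic, formed in the flask; with P and O syn-periplanar the C4 methyl and the ester carbonyl lie on the same side | C[C@H]([O-])[C@@](COC(=O)/C(C)=C\C)(C(=O)OC/C=C/c1ccc(OC)c(OC)c1)P(=O)(OCC(F)(F)F)OCC(F)(F)F.[K+] | intermediate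
14 | Morinin L, (E)-3-(3,4-dimethoxyphenyl)allyl (Z)-2-{[(Z)-2-methylbut-2-enoyl]oxymethyl}but-2-enoate | C/C=C(/C)C(=O)OC/C(=C/C)C(=O)OC/C=C/c1ccc(OC)c(OC)c1 | target

**Step count and risks**

Total steps: 7. Longest linear sequence: 6 (steps 1, 2, 3, 4, 5 and 7; step 6 is a one-step branch).

Steps most likely to fail:

1. Step 7. Beta-elimination of the carboxylate from the adduct carbanion, or addition of that carbanion to a further molecule of acrylate, may outrun the olefination. The Z geometry may also erode through reversible allylic attack of excess carboxylate on the product. The fallback sets out from 4 and returns at 14, using known reaction types: the oxygen-bearing CH2 is installed by alkylation instead of conjugate addition, as a silyl ether that is a poor leaving group.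
   - The sodium carbanion of 4 (NaH, THF, 0 °C) is alkylated with (chloromethoxy)triisopropylsilane, an alkoxymethylation of the kind known for other alpha-chloro ethers. This should give (E)-3-(3,4-dimethoxyphenyl)allyl 2-[bis(2,2,2-trifluoroethoxy)phosphoryl]-3-[(triisopropylsilyl)oxy]propanoate F1.
   - A conventional Still-Gennari olefination (KN(SiMe3)2, 18-crown-6, THF, −78 °C, then 11) should give (E)-3-(3,4-dimethoxyphenyl)allyl (Z)-2-{[(triisopropylsilyl)oxy]methyl}but-2-enoate F2.
   - HF·pyridine in THF at 0 °C should free (E)-3-(3,4-dimethoxyphenyl)allyl (Z)-2-(hydroxymethyl)but-2-enoate F3.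
   - A Mitsunobu esterification with 9 (PPh3, diisopropyl azodicarboxylate, THF, 0 °C) activates the alcohol and not the acid, and rejoins the route at 14.

2. Step 5. The cinnamyl double bond may be epoxidised by the perseleninic acid that forms from the selenium by-product and excess peroxide, selenenic acid may add back to that double bond, and the very electrophilic acrylate may hydrate or polymerise during aqueous work-up. The fallback sets out from 4 and returns at 8, bypassing steps 3 to 5 with a Mannich methylenation that needs no oxidant.
   - Compound 4 with dimethyl(methylene)ammonium iodide and i-Pr2NEt in CH2Cl2 at 0 °C should give the Mannich base (E)-3-(3,4-dimethoxyphenyl)allyl 2-[bis(2,2,2-trifluoroethoxy)phosphoryl]-3-(dimethylamino)propanoate F4.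
   - N-Methylation with MeI should give [2-{[(E)-3-(3,4-dimethoxyphenyl)allyl]oxycarbonyl}-2-[bis(2,2,2-trifluoroethoxy)phosphoryl]ethyl]trimethylammonium iodide F5.
   - F5 should lose trimethylamine by E1cB elimination in a cold two-phase CH2Cl2/aq. NaHCO3 mixture and deliver 8.

3. Step 1. Hydroxide may attack phosphorus as well as the carboxyl carbon, with loss of a trifluoroethoxy group. The fallback sets out from 1 and 3 and returns at 4, avoiding the free acid. It is a DMAP-catalysed transesterification in toluene at reflux over 4 Å molecular sieves, in which the phosphonoacetate loses methanol through its phosphonoketene and the ketene is trapped by the cinnamyl alcohol. No new compound is made on the way (F0).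

Further compounds
F1 | step 7 | (E)-3-(3,4-dimethoxyphenyl)allyl 2-[bis(2,2,2-trifluoroethoxy)phosphoryl]-3-[(triisopropylsilyl)oxy]propanoate | CC(C)[Si](OCC(C(=O)OC/C=C/c1ccc(OC)c(OC)c1)P(=O)(OCC(F)(F)F)OCC(F)(F)F)(C(C)C)C(C)C
F2 | step 7 | (E)-3-(3,4-dimethoxyphenyl)allyl (Z)-2-{[(triisopropylsilyl)oxy]methyl}but-2-enoate | C/C=C(/CO[Si](C(C)C)(C(C)C)C(C)C)C(=O)OC/C=C/c1ccc(OC)c(OC)c1
F3 | step 7 | (E)-3-(3,4-dimethoxyphenyl)allyl (Z)-2-(hydroxymethyl)but-2-enoate | C/C=C(/CO)C(=O)OC/C=C/c1ccc(OC)c(OC)c1
F4 | step 5 | (E)-3-(3,4-dimethoxyphenyl)allyl 2-[bis(2,2,2-trifluoroethoxy)phosphoryl]-3-(dimethylamino)propanoate | CN(C)CC(C(=O)OC/C=C/c1ccc(OC)c(OC)c1)P(=O)(OCC(F)(F)F)OCC(F)(F)F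
F5 | step 5 | [2-{[(E)-3-(3,4-dimethoxyphenyl)allyl]oxycarbonyl}-2-[bis(2,2,2-trifluoroethoxy)phosphoryl]ethyl]trimethylammonium iodide | C[N+](C)(C)CC(C(=O)OC/C=C/c1ccc(OC)c(OC)c1)P(=O)(OCC(F)(F)F)OCC(F)(F)F.[I-]
F0 | step 1 | none | none
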